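**Plan**

Labels: in ring B, B1 carries CO2H, B2 OH, B3 H, B4 the depside oxygen, B5 H and B6 pentyl. Ring A is the 2-hydroxy-4-methoxy-6-(2-oxoheptyl)benzoyl unit.
Cuts: first the depside bond (ring A C(=O)–O–B4), then the ArCH2–C(=O) bond of the ring A side chain, then ring B at B1–B6, B1–B2, B3–B4 and B4–B5.
Enabling feature: B3–H lies between two oxygens (B2–O and B4–O) that must be told apart, with carboxyl on B1, pentyl on B6 and H on B5. An ester-bearing vinylketene (C=O becomes B4–OH) and an ynol ether (C–OEt becomes B2, CH becomes B3) give exactly this pattern.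
Forward: heptanal is taken to 2-pentylacrolein and then to the unsaturated diazo keto ester, and ring B forms in one operation. Ring A is bought and only its side chain is extended. The rings are joined at the single free phenol, and hydrogenolysis followed by chelation-directed de-ethylation finishes the route.
Stereochemistry: the target has no stereocentre and no stereogenic double bond, so nothing has to be set. Two transient racemic centres are erased on the way.

Key step: step 4

Remark: benzyl diazoacetate, ethoxyacetylene, methyl everninate and N-methoxy-N-methylhexanamide are taken as catalogue compounds, and LiN(iPr)2 is used as a commercial solution.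

**Step 1**
Reactants: 1 heptanal
Product: 2 2-methylideneheptanal (2-pentylacrolein)
Conditions: 37% aq. HCHO, pyrrolidine (10 mol%), EtCO2H (10 mol%), i-PrOH, 45 °C
Reagents that add atoms: formaldehyde, C=O
Why: Amine-catalysed Mannich condensation, in which the enamine of heptanal adds to the formaldehyde iminium ion and the amine is eliminated; this is a standard alpha-methylenation of unbranched aldehydes and stops cleanly because the product has no alpha-hydrogen.

**Step 2**
Reactants: 2 2-methylideneheptanal, 3 benzyl diazoacetate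
Product: 5 benzyl 2-diazo-3-hydroxy-4-methylidenenonanoate (racemic), via lithiated benzyl diazoacetate 4 (not isolated)
Conditions: 3, LiN(iPr)2, THF, –78 °C; then 2, –78 °C; AcOH quench
Reagents that add atoms: none
Why: Aldol-type 1,2-addition of a lithiated diazoacetate to an aldehyde is standard, the hard carbanion at –78 °C should prefer the carbonyl of the alpha-branched enal over conjugate or dipolar addition, and the new carbinol centre is racemic and is removed in step 3.

**Step 3**
Reactants: 5 benzyl 2-diazo-3-hydroxy-4-methylidenenonanoate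
Product: 6 benzyl 2-diazo-4-methylidene-3-oxononanoate
Conditions: 2-iodoxybenzoic acid (IBX), DMSO, rt, dark
Reagents that add atoms: none
Why: IBX oxidation of alpha-diazo-beta-hydroxy esters to alpha-diazo-beta-keto esters is a known neutral transformation that leaves the diazo group and the 1,1-disubstituted alkene untouched, and the allylic nature of the alcohol helps here.

**Step 4**
Reactants: 6 benzyl 2-diazo-4-methylidene-3-oxononanoate, 7 ethoxyacetylene
Product: 12 benzyl 2-ethoxy-4-hydroxy-6-pentylbenzoate, via benzyloxycarbonyl vinylketene 8 (not isolated), via 4-vinylcyclobutenone 9 (not isolated), via dienylketene 10 (not isolated), via cyclohexa-2,4-dienone 11 (not isolated)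
Conditions: 7 (3 equiv), ClCH2CH2Cl, hν (254 nm, quartz), 20 °C; evaporate excess 7; PhMe, 90 °C
Reagents that add atoms: none
Why: Proposed new method: light expels N2 from 6 and the 1-pentylvinyl group moves from the ketone carbon to the diazo carbon (Wolff rearrangement, bond B1–B6), which turns the old ketone carbon into the ketene carbonyl of 8, made more electrophilic by the geminal ester. The unsubstituted, nucleophilic carbon of 7 attacks that carbonyl carbon (B3–B4) and the ethoxy-bearing carbon closes onto the ketene alpha-carbon (B1–B2), a [2+2] cycloaddition that gives 9 with H next to C=O and OEt next to the quaternary carbon. On heating, 9 opens by a reversible conrotatory 4-pi electrocyclic cleavage of the B1–B4 bond to 10, ring B then closes by a disrotatory 6-pi electrocyclisation of the ketene carbon onto the CH2 terminus (B4–B5), and 11 enolises to the phenol 12. The closest known reaction type is the photochemical Danheiser benzannulation of alpha,beta-unsaturated alpha-diazo ketones with alkoxy- and siloxyalkynes, and the untested element is the ester on the diazo carbon. Three selectivities are needed: migration of vinyl and not of benzyloxy (carbon on a ketone migrates far more readily than alkoxy on an ester), [2+2] and not [4+2] addition (the ester C=O is a poor heterodiene terminus and the 1,1-disubstituted vinyl group is twisted out of the s-cis diene geometry), and CH-to-carbonyl orientation (fixed by the polarisation of the ynol ether), while a dienylketene of the wrong geometry simply recloses to 9 until the irreversible aromatisation drains the equilibrium. No stereocentre survives, since the quaternary carbon of 9 is formed racemic and becomes trigonal again in 10.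

**Step 5**
Reactants: 13 methyl 2-hydroxy-4-methoxy-6-methylbenzoate (methyl everninate)
Product: 14 methyl 2-(benzyloxy)-4-methoxy-6-methylbenzoate
Conditions: BnBr, K2CO3, DMF, 60 °C
Reagents that add atoms: benzyl bromide, BrCc1ccccc1
Why: Williamson etherification, in which warming in DMF overcomes the hydrogen bond of the phenol to the ester; the benzyl group blocks the acidic OH during lithiation and leaves later by hydrogenolysis.

**Step 6**
Reactants: 14 methyl 2-(benzyloxy)-4-methoxy-6-methylbenzoate, 15 N-methoxy-N-methylhexanamide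
Product: 17 methyl 2-(benzyloxy)-4-methoxy-6-(2-oxoheptyl)benzoate, via benzylic organolithium 16 (not isolated)
Conditions: LiN(iPr)2, THF, –78 °C; then 15, –78 → –40 °C; AcOH quench
Reagents that add atoms: none
Why: Lateral lithiation of an ortho-toluate followed by Weinreb ketone synthesis, in which the ester acidifies the ortho methyl group, the doubly ortho-substituted ester resists self-condensation, and the chelated tetrahedral adduct prevents over-addition and proton exchange until the quench.

**Step 7**
Reactants: 17 methyl 2-(benzyloxy)-4-methoxy-6-(2-oxoheptyl)benzoate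
Product: 18 2-(benzyloxy)-4-methoxy-6-(2-oxoheptyl)benzoic acid
Conditions: KOH, EtOH–H2O, reflux; then cold 1 M HCl to pH 3
Reagents that add atoms: potassium hydroxide, [K+].[OH-]
Why: Saponification with hot aqueous-ethanolic KOH is the usual way to free 2,6-disubstituted benzoic acids of this series, the ethers and the ketone are inert to hydroxide, and cold acidification avoids acid-induced cyclodehydration.

**Step 8**
Reactants: 18 2-(benzyloxy)-4-methoxy-6-(2-oxoheptyl)benzoic acid, 12 benzyl 2-ethoxy-4-hydroxy-6-pentylbenzoate
Product: 20 benzyl 4-{[2-(benzyloxy)-4-methoxy-6-(2-oxoheptyl)benzoyl]oxy}-2-ethoxy-6-pentylbenzoate, via mixed trifluoroacetic anhydride 19 (not isolated)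
Conditions: (CF3CO)2O, PhMe, 0 °C → rt
Reagents that add atoms: none
Why: Classical depside esterification through the mixed trifluoroacetic anhydride, which transfers the hindered, electron-rich aroyl group to the only free hydroxyl of 12 (B4–OH), so no site selectivity is required.

**Step 9**
Reactants: 20 benzyl 4-{[2-(benzyloxy)-4-methoxy-6-(2-oxoheptyl)benzoyl]oxy}-2-ethoxy-6-pentylbenzoate
Product: 21 2-ethoxy-4-{[2-hydroxy-4-methoxy-6-(2-oxoheptyl)benzoyl]oxy}-6-pentylbenzoic acid
Conditions: H2 (1 atm), 10% Pd/C, EtOAc, rt
Reagents that add atoms: none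
Why: Catalytic hydrogenolysis removes the benzyl ether and the benzyl ester together and spares the aryl ester, the non-conjugated ketone and the alkyl aryl ethers; it is placed before the BCl3 step because BCl3 would attack both benzyl groups at rates comparable to the ethyl ether and give mixtures.

**Step 10**
Reactants: 21 2-ethoxy-4-{[2-hydroxy-4-methoxy-6-(2-oxoheptyl)benzoyl]oxy}-6-pentylbenzoic acid
Product: 22 2-hydroxy-4-{[2-hydroxy-4-methoxy-6-(2-oxoheptyl)benzoyl]oxy}-6-pentylbenzoic acid (target CNP0358566.0)
Conditions: BCl3 (1 M in CH2Cl2, excess), CH2Cl2, –78 → 0 °C; then H2O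
Reagents that add atoms: none
Why: Chelation-directed ether cleavage, in which boron binds the B1 carboxyl and the adjacent B2 ethoxy oxygen in a six-membered chelate and chloride removes the ethyl group by SN2 attack, whereas the ring A methoxy group is para to its carbonyl, cannot chelate and should stay intact at or below 0 °C.

**Compound list**

1 | heptanal | CCCCCCC=O | starting material
2 | 2-methylideneheptanal (2-pentylacrolein) | C=C(CCCCC)C=O | intermediate
3 | benzyl diazoacetate | [N-]=[N+]=CC(=O)OCc1ccccc1 | starting material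
4 | benzyl 2-diazo-2-lithioacetate (formed in the flask) | [Li]C(=[N+]=[N-])C(=O)OCc1ccccc1 | intermediate
5 | benzyl 2-diazo-3-hydroxy-4-methylidenenonanoate (racemic) | C=C(CCCCC)C(O)C(=[N+]=[N-])C(=O)OCc1ccccc1 | intermediate
6 | benzyl 2-diazo-4-methylidene-3-oxononanoate | C=C(CCCCC)C(=O)C(=[N+]=[N-])C(=O)OCc1ccccc1 | intermediate
7 | ethoxyacetylene | C#COCC | starting material
8 | benzyl 3-methylidene-2-(oxomethylidene)octanoate, the vinylketene (formed in the flask) | C=C(CCCCC)C(=C=O)C(=O)OCc1ccccc1 | intermediate
9 | benzyl 2-ethoxy-1-(hept-1-en-2-yl)-4-oxocyclobut-2-ene-1-carboxylate (racemic, formed in the flask) | CCCCCC(=C)C1(C(=O)OCc2ccccc2)C(=O)C=C1OCC | intermediate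
10 | benzyl (2Z)-3-ethoxy-2-(hept-1-en-2-yl)-5-oxopenta-2,4-dienoate, ketene arm cis to the vinyl group (formed in the flask) | O=C=C/C(OCC)=C(\C(=C)CCCCC)C(=O)OCc1ccccc1 | intermediate
11 | benzyl 6-ethoxy-4-oxo-2-pentylcyclohexa-1,5-diene-1-carboxylate (formed in the flask) | O=C1C=C(OCC)C(C(=O)OCc2ccccc2)=C(CCCCC)C1 | intermediate
12 | benzyl 2-ethoxy-4-hydroxy-6-pentylbenzoate | CCCCCc1cc(O)cc(OCC)c1C(=O)OCc1ccccc1 | intermediate
13 | methyl 2-hydroxy-4-methoxy-6-methylbenzoate (methyl everninate) | COC(=O)c1c(C)cc(OC)cc1O | starting material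
14 | methyl 2-(benzyloxy)-4-methoxy-6-methylbenzoate | COC(=O)c1c(C)cc(OC)cc1OCc1ccccc1 | intermediate
15 | N-methoxy-N-methylhexanamide | CCCCCC(=O)N(C)OC | starting material
16 | methyl 2-(benzyloxy)-6-(lithiomethyl)-4-methoxybenzoate (formed in the flask) | [Li]Cc1cc(OC)cc(OCc2ccccc2)c1C(=O)OC | intermediate
17 | methyl 2-(benzyloxy)-4-methoxy-6-(2-oxoheptyl)benzoate | CCCCCC(=O)Cc1cc(OC)cc(OCc2ccccc2)c1C(=O)OC | intermediate
18 | 2-(benzyloxy)-4-methoxy-6-(2-oxoheptyl)benzoic acid | CCCCCC(=O)Cc1cc(OC)cc(OCc2ccccc2)c1C(=O)O | intermediate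
19 | 2-(benzyloxy)-4-methoxy-6-(2-oxoheptyl)benzoic trifluoroacetic anhydride (formed in the flask) | CCCCCC(=O)Cc1cc(OC)cc(OCc2ccccc2)c1C(=O)OC(=O)C(F)(F)F | intermediate
20 | benzyl 4-{[2-(benzyloxy)-4-methoxy-6-(2-oxoheptyl)benzoyl]oxy}-2-ethoxy-6-pentylbenzoate | CCCCCC(=O)Cc1cc(OC)cc(OCc2ccccc2)c1C(=O)Oc1cc(OCC)c(C(=O)OCc2ccccc2)c(CCCCC)c1 | intermediate
21 | 2-ethoxy-4-{[2-hydroxy-4-methoxy-6-(2-oxoheptyl)benzoyl]oxy}-6-pentylbenzoic acid | CCCCCC(=O)Cc1cc(OC)cc(O)c1C(=O)Oc1cc(OCC)c(C(=O)O)c(CCCCC)c1 | intermediate
22 | 2-hydroxy-4-{[2-hydroxy-4-methoxy-6-(2-oxoheptyl)benzoyl]oxy}-6-pentylbenzoic acid (achiral) | CCCCCC(=O)Cc1cc(OC)cc(O)c1C(=O)Oc1cc(O)c(C(=O)O)c(CCCCC)c1 | target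

**Totals**

Total step count: 10.
Longest linear sequence: 7 steps (1, 2, 3, 4, 8, 9, 10, from heptanal). The ring A branch contributes steps 5–7.

**Steps most likely to fail**

**Step 4 (key step).**
- The ketene may be intercepted through its ester carbonyl in a [4+2] sense.
- The vinylketene may react as a diene, which would exchange the roles of the two oxygens.
- The photogenerated carbene may add to the ynol ether before the vinyl group migrates.
- The diazo group may undergo slow dipolar cycloaddition in the dark.
- The ketene may dimerise.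

The fallback uses known chemistry only. It sets out from acid 18 and comes back at target 22. Commercial olivetolic acid (2,4-dihydroxy-6-pentylbenzoic acid) is esterified with benzyl bromide and KHCO3 in DMF to benzyl 2,4-dihydroxy-6-pentylbenzoate F1. In F1 the two oxygens are told apart by the hydrogen bond from B2–OH to the ester, not by a protecting group. Acid 18 and F1 are joined with trifluoroacetic anhydride in toluene (through 19) at the unchelated B4–OH. This gives benzyl 4-{[2-(benzyloxy)-4-methoxy-6-(2-oxoheptyl)benzoyl]oxy}-2-hydroxy-6-pentylbenzoate F2. Hydrogenolysis (H2, 10% Pd/C, EtOAc) then gives 22.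

**Step 8.**
- The activated acid may cyclodehydrate through the enol of its own ketone faster than it acylates the phenol.
- The activated benzylic methylene may be trifluoroacetylated.

The fallback masks the ketone. It sets out from keto ester 17 and comes back at depside 20.
- Ketalisation of 17 with 1,2-bis(trimethylsiloxy)ethane and catalytic Me3SiOTf (CH2Cl2, –78 → –20 °C) gives methyl 2-(benzyloxy)-4-methoxy-6-[(2-pentyl-1,3-dioxolan-2-yl)methyl]benzoate F3.
- KOH in DMSO–H2O at 100 °C, then cold dilute HCl to pH 5, gives 2-(benzyloxy)-4-methoxy-6-[(2-pentyl-1,3-dioxolan-2-yl)methyl]benzoic acid F4.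
- Steglich-type esterification of F4 with phenol 12 (EDC·HCl, DMAP, CH2Cl2) gives the ketal-protected depside F5.
- Mild hydrolysis of F5 (pyridinium tosylate, wet acetone) releases the ketone and delivers 20.

**Step 10.**
- SN2 removal of an ethyl group is slower than that of a methyl group, so the reaction may need forcing.
- Forcing may cost the ring A methyl ether, cleave the boron-activated depside ester, or cause decarboxylation.

The fallback changes the B2 protecting group at the level of the ring-forming step, so that the last unmasking is a Brønsted-acid elimination. It sets out from diazo keto ester 6 and comes back at target 22.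
- Diazo keto ester 6 is irradiated under the conditions of step 4 with tert-butoxyacetylene F6. This known ynol ether has to be prepared beforehand, and its excess is stripped off before the heating stage. The product is benzyl 2-tert-butoxy-4-hydroxy-6-pentylbenzoate F7.
- Acylation of F7 with 18 as in step 8 gives benzyl 4-{[2-(benzyloxy)-4-methoxy-6-(2-oxoheptyl)benzoyl]oxy}-2-tert-butoxy-6-pentylbenzoate F8.
- Hydrogenolysis of F8 gives 2-tert-butoxy-4-{[2-hydroxy-4-methoxy-6-(2-oxoheptyl)benzoyl]oxy}-6-pentylbenzoic acid F9.
- Brief treatment of F9 with CF3CO2H in CH2Cl2 at 0 °C removes the tert-butyl group and gives 22.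

**Further compounds**

F1 | step 4 | benzyl 2,4-dihydroxy-6-pentylbenzoate | CCCCCc1cc(O)cc(O)c1C(=O)OCc1ccccc1
F2 | step 4 | benzyl 4-{[2-(benzyloxy)-4-methoxy-6-(2-oxoheptyl)benzoyl]oxy}-2-hydroxy-6-pentylbenzoate | CCCCCC(=O)Cc1cc(OC)cc(OCc2ccccc2)c1C(=O)Oc1cc(O)c(C(=O)OCc2ccccc2)c(CCCCC)c1
F3 | step 8 | methyl 2-(benzyloxy)-4-methoxy-6-[(2-pentyl-1,3-dioxolan-2-yl)methyl]benzoate | CCCCCC1(Cc2cc(OC)cc(OCc3ccccc3)c2C(=O)OC)OCCO1
F4 | step 8 | 2-(benzyloxy)-4-methoxy-6-[(2-pentyl-1,3-dioxolan-2-yl)methyl]benzoic acid | CCCCCC1(Cc2cc(OC)cc(OCc3ccccc3)c2C(=O)O)OCCO1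
F5 | step 8 | benzyl 4-({2-(benzyloxy)-4-methoxy-6-[(2-pentyl-1,3-dioxolan-2-yl)methyl]benzoyl}oxy)-2-ethoxy-6-pentylbenzoate | CCCCCC1(Cc2cc(OC)cc(OCc3ccccc3)c2C(=O)Oc2cc(OCC)c(C(=O)OCc3ccccc3)c(CCCCC)c2)OCCO1
F6 | step 10 | tert-butoxyacetylene | C#COC(C)(C)C
F7 | step 10 | benzyl 2-tert-butoxy-4-hydroxy-6-pentylbenzoate | CCCCCc1cc(O)cc(OC(C)(C)C)c1C(=O)OCc1ccccc1
F8 | step 10 | benzyl 4-{[2-(benzyloxy)-4-methoxy-6-(2-oxoheptyl)benzoyl]oxy}-2-tert-butoxy-6-pentylbenzoate | CCCCCC(=O)Cc1cc(OC)cc(OCc2ccccc2)c1C(=O)Oc1cc(OC(C)(C)C)c(C(=O)OCc2ccccc2)c(CCCCC)c1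
F9 | step 10 | 2-tert-butoxy-4-{[2-hydroxy-4-methoxy-6-(2-oxoheptyl)benzoyl]oxy}-6-pentylbenzoic acid | CCCCCC(=O)Cc1cc(OC)cc(O)c1C(=O)Oc1cc(OC(C)(C)C)c(C(=O)O)c(CCCCC)c1
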